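**Retrosynthetic overview**
1. Yanuthone X2 ⇒ its C5 silyl ether ⇒ an acyclic (S)-α-chloro-α-farnesyl-β-keto aldehyde. Both rings are cut in one move: the oxirane at C1–O7 (alkoxide SN2 on a tertiary chloride) and the carbocycle at C5–C6 (vinylogous aldol of the γ-carbon of a β-methoxy enone onto the formyl group).
2. The chloro aldehyde ⇒ the 2-farnesyl β-keto aldehyde by catalytic enantioselective chlorination. This one quaternary centre later dictates C6 and C5.
3. The β-keto aldehyde ⇒ an acyclic vinylogous-ester methyl ketone by two kinetic α′-enolate reactions (farnesyl bromide, then a formate).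
4. The vinylogous ester ⇒ methanol + an ynone ⇒ silyl propargyl ether + acetyl Weinreb amide. This fixes the OMe position.
5. Ring order: no ring exists until the last step. There the cyclohexenone closes first and the oxirane directly after it, in the same operation.

Assumption: the (S,S) ligand of step 5 is taken to give (S)-11 (the mirror-image ligand is equally available if the sense is opposite), and LDA and LiTMP are used as purchased reagents.

**Step 1**
Reactants: 1 tert-butyldimethyl(prop-2-yn-1-yloxy)silane; 2 N-methoxy-N-methylacetamide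
Product: 4 5-[(tert-butyldimethylsilyl)oxy]pent-3-yn-2-one, via lithium acetylide 3 (not isolated)
Conditions: n-BuLi, THF, −78 °C; then 2, −78 → 0 °C; H2O
Reagents that add atoms: none
Why: Weinreb ketone synthesis, in which the acetylide adds only once because the chelated tetrahedral adduct survives until work-up; no stereocenter is formed.

**Step 2**
Reactants: 4 5-[(tert-butyldimethylsilyl)oxy]pent-3-yn-2-one
Product: 5 (3E)-5-[(tert-butyldimethylsilyl)oxy]-4-methoxypent-3-en-2-one
Conditions: MeOH, NaOMe (5 mol %), 0 °C
Reagents that add atoms: methanol, CO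
Why: Base-catalysed oxa-Michael addition puts OMe regiospecifically on the β-carbon of the ynone, and reversible methoxide addition equilibrates to the more stable E enol ether (OMe trans to the acyl group, CH2OTBS cis to it), the geometry needed for the later ring closure.

**Step 3**
Reactants: 5 (3E)-5-[(tert-butyldimethylsilyl)oxy]-4-methoxypent-3-en-2-one; 6 (2E,6E)-farnesyl bromide
Product: 8 (2E,7E,11E)-1-[(tert-butyldimethylsilyl)oxy]-2-methoxy-8,12,16-trimethylheptadeca-2,7,11,15-tetraen-4-one, via lithium enolate 7 (not isolated)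
Conditions: LDA (lithium diisopropylamide), THF, −78 °C; then 6, DMPU, −78 → −30 °C
Reagents that add atoms: none
Why: Kinetic deprotonation of a β-alkoxy enone occurs at the α′-methyl group (Stork–Danheiser-type cross-conjugated enolate), and SN2 alkylation with the primary allylic bromide keeps both E alkenes; no stereocenter is formed.

**Step 4**
Reactants: 8 (2E,7E,11E)-1-[(tert-butyldimethylsilyl)oxy]-2-methoxy-8,12,16-trimethylheptadeca-2,7,11,15-tetraen-4-one
Product: 10 (4E)-6-[(tert-butyldimethylsilyl)oxy]-5-methoxy-3-oxo-2-[(2E,6E)-3,7,11-trimethyldodeca-2,6,10-trien-1-yl]hex-4-enal, via lithium enolate 9 (not isolated)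
Conditions: LDA, THF, −78 °C; then HCO2CH2CF3, −78 °C; pH 7 buffer
Reagents that add atoms: 2,2,2-trifluoroethyl formate, O=COCC(F)(F)F
Why: Crossed Claisen formylation of the kinetic α′-enolate with an activated formate, driven by formation of the chelated enolate of the product; the new C-2 centre is enolisable and is deliberately left uncontrolled.

**Step 5**
Reactants: 10 (4E)-6-[(tert-butyldimethylsilyl)oxy]-5-methoxy-3-oxo-2-[(2E,6E)-3,7,11-trimethyldodeca-2,6,10-trien-1-yl]hex-4-enal
Product: 11 (2S,4E)-6-[(tert-butyldimethylsilyl)oxy]-2-chloro-5-methoxy-3-oxo-2-[(2E,6E)-3,7,11-trimethyldodeca-2,6,10-trien-1-yl]hex-4-enal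
Conditions: NCS, Cu(OTf)2 (10 mol %), (S,S)-Ph-BOX [2,2′-isopropylidenebis((4S)-4-phenyl-2-oxazoline)] (12 mol %), 4 Å MS, Et2O, −20 °C
Reagents that add atoms: N-chlorosuccinimide, O=C1CCC(=O)N1Cl
Why: Proposed new method: the enol of 10 should bind Cu(OTf)2/bis(oxazoline) as a bidentate 1,3-dicarbonyl enolate just as 2-alkyl β-keto esters do, the ligand shields one enolate face and NCS delivers Cl+ to the open face to set the quaternary C-2 as S, with the size difference between formyl H and the acyl arm favouring one chelate geometry; the closest known reaction type is the Lewis-acid-catalysed enantioselective α-chlorination of 2-substituted β-keto esters.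

**Step 6**
Reactants: 11 (2S,4E)-6-[(tert-butyldimethylsilyl)oxy]-2-chloro-5-methoxy-3-oxo-2-[(2E,6E)-3,7,11-trimethyldodeca-2,6,10-trien-1-yl]hex-4-enal
Product: 15 yanuthone X2 [(1R,5S,6R)-5-hydroxy-4-methoxy-1-[(2E,6E)-3,7,11-trimethyldodeca-2,6,10-trien-1-yl]-7-oxabicyclo[4.1.0]hept-3-en-2-one], via lithium dienolate 12 (not isolated), via lithium chlorohydrin alkoxide 13 (not isolated), via silyl ether 14 (not isolated)
Conditions: LiTMP (lithium 2,2,6,6-tetramethylpiperidide, 1.0 equiv), THF, −78 → 0 °C; then Et3N·3HF, 0 °C → rt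
Reagents that add atoms: none
Why: Proposed new method: because C-2 is quaternary the only acidic C–H of 11 is the γ-CH2 of the vinylogous ester, so the hindered amide gives dienolate 12, whose γ-carbon can reach only the formyl carbon through a six-membered transition state (α-attack would give a four-membered ring), the aldehyde reacts in its Cornforth conformer (C=O anti to C–Cl) with the silyloxy group on the outside of the dienolate so that in 13 the alkoxide is trans-diaxial to chloride and cis to OTBS, and a stereospecific 3-exo-tet SN2 displacement of the tertiary α-keto chloride with inversion then closes the oxirane, consuming the single equivalent of base as LiCl, so that C-2 of 11 fixes C1, C6 and C5 of the product (OH cis to the oxirane oxygen) before fluoride removes the silyl group; the closest known reaction types are the Darzens condensation of α-chloro ketones, the domino Michael/aldol/SN2 synthesis of epoxycyclohexanones and intramolecular vinylogous aldol reactions.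

**Compound list**
1 | tert-butyldimethyl(prop-2-yn-1-yloxy)silane | C#CCO[Si](C)(C)C(C)(C)C | starting material
2 | N-methoxy-N-methylacetamide | CC(=O)N(C)OC | starting material
3 | lithium 3-[(tert-butyldimethylsilyl)oxy]prop-1-yn-1-ide | [Li+].[C-]#CCO[Si](C)(C)C(C)(C)C | intermediate
4 | 5-[(tert-butyldimethylsilyl)oxy]pent-3-yn-2-one | CC(=O)C#CCO[Si](C)(C)C(C)(C)C | intermediate
5 | (3E)-5-[(tert-butyldimethylsilyl)oxy]-4-methoxypent-3-en-2-one | CC(=O)/C=C(/OC)CO[Si](C)(C)C(C)(C)C | intermediate
6 | (2E,6E)-farnesyl bromide | BrC/C=C(\C)CC/C=C(\C)CCC=C(C)C | starting material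
7 | lithium α′-enolate of 5 | [Li+].C=C([O-])/C=C(/OC)CO[Si](C)(C)C(C)(C)C | intermediate
8 | (2E,7E,11E)-1-[(tert-butyldimethylsilyl)oxy]-2-methoxy-8,12,16-trimethylheptadeca-2,7,11,15-tetraen-4-one | CC(C)(C)[Si](C)(C)OC/C(OC)=C\C(=O)CC/C=C(\C)CC/C=C(\C)CCC=C(C)C | intermediate
9 | lithium α′-enolate of 8 (enolate geometry not defined) | [Li+].CC(C)(C)[Si](C)(C)OC/C(OC)=C\C([O-])=CC/C=C(\C)CC/C=C(\C)CCC=C(C)C | intermediate
10 | (4E)-6-[(tert-butyldimethylsilyl)oxy]-5-methoxy-3-oxo-2-[(2E,6E)-farnesyl]hex-4-enal (C-2 labile, mainly enol) | CC(C)(C)[Si](C)(C)OC/C(OC)=C\C(=O)C(C=O)C/C=C(\C)CC/C=C(\C)CCC=C(C)C | intermediate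
11 | (2S,4E)-6-[(tert-butyldimethylsilyl)oxy]-2-chloro-5-methoxy-3-oxo-2-[(2E,6E)-farnesyl]hex-4-enal | CC(C)(C)[Si](C)(C)OC/C(OC)=C\C(=O)[C@@](Cl)(C=O)C/C=C(\C)CC/C=C(\C)CCC=C(C)C | intermediate
12 | lithium γ-dienolate of 11 (diene geometry not defined) | [Li+].CC(C)(C)[Si](C)(C)OC=C(OC)C=C([O-])[C@@](Cl)(C=O)C/C=C(\C)CC/C=C(\C)CCC=C(C)C | intermediate
13 | lithium alkoxide of (4S,5R,6S)-4-[(tert-butyldimethylsilyl)oxy]-6-chloro-6-[(2E,6E)-farnesyl]-5-hydroxy-3-methoxycyclohex-2-en-1-one | [Li+].COC1=CC(=O)[C@](Cl)(C/C=C(\C)CC/C=C(\C)CCC=C(C)C)[C@H]([O-])[C@@H]1O[Si](C)(C)C(C)(C)C | intermediate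
14 | (1R,5S,6R)-5-[(tert-butyldimethylsilyl)oxy]-4-methoxy-1-[(2E,6E)-farnesyl]-7-oxabicyclo[4.1.0]hept-3-en-2-one | COC1=CC(=O)[C@]2(C/C=C(\C)CC/C=C(\C)CCC=C(C)C)O[C@@H]2[C@@H]1O[Si](C)(C)C(C)(C)C | intermediate
15 | yanuthone X2, (1R,5S,6R)-5-hydroxy-4-methoxy-1-[(2E,6E)-farnesyl]-7-oxabicyclo[4.1.0]hept-3-en-2-one | COC1=CC(=O)[C@]2(C/C=C(\C)CC/C=C(\C)CCC=C(C)C)O[C@@H]2[C@@H]1O | target

**Totals**
Total step count: 6. Longest linear sequence: 6 (1 → 4 → 5 → 8 → 10 → 11 → 15).

**Three steps most likely to fail**

Highest risk, step 6. The aldolate 13 can also undergo retro-aldol cleavage of the other ring bond (between the chloride-bearing carbon and the carbinol carbon). That gives an open-chain α-alkoxy aldehyde, which collapses to a very stabilised, unreactive anion. The formyl group of 11 can be lost by attack of the base, and product 14 can suffer base-induced opening of the oxirane.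
The fallback makes the two rings separately under Lewis-acidic conditions. It sets out from 11. TBSOTf/Et3N in CH2Cl2 at −78 °C soft-enolises the vinylogous ester to the silyl dienol ether F1. Under the same silyl triflate this undergoes an intramolecular vinylogous Mukaiyama aldol reaction to the isolable bis-silylated chlorohydrin F2. TBAF in THF at 0 °C then frees the alkoxide next to the chloride, which closes the oxirane, and removes the second silyl group. This rejoins the route at 15.

Second risk, step 5. A β-keto aldehyde is an untested substrate class for this catalysis, so the ee may be low. The Lewis acid may also cyclise 10 to a γ-pyrone with loss of methanol.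
The fallback replaces catalyst control by a covalently bound, separable auxiliary. It sets out from 10, which is condensed with 1-phenylethylamine of the hand that gives (S)-11 (4 Å MS, CH2Cl2) to the hydrogen-bonded Z-enaminone F3. NCS at −78 °C chlorinates the enamine carbon on the face away from the phenyl group to give the α-chloro aldimine F4, whose diastereomers can be separated by chromatography. Hydrolysis in a cold aqueous oxalic acid/ether two-phase system rejoins the route at 11.

Third risk, step 4. Formylation may occur at oxygen or at the γ-carbon, and free 10 is prone to γ-pyrone formation on acidic work-up.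
The fallback reaches the aldehyde oxidation level by aldol addition and oxidation instead of acylation. It sets out from 8, whose enolate 9 is trapped with monomeric formaldehyde at −78 °C to give the β-hydroxy ketone F5. Neutral oxidation with IBX in EtOAc then rejoins the route at 10.

**Further compounds**
F1 | step 6 | silyl dienol ether of 11 (diene geometry not defined) | CC(C)(C)[Si](C)(C)OC=C(OC)C=C(O[Si](C)(C)C(C)(C)C)[C@@](Cl)(C=O)C/C=C(\C)CC/C=C(\C)CCC=C(C)C
F2 | step 6 | (4S,5R,6S)-4,5-bis[(tert-butyldimethylsilyl)oxy]-6-chloro-6-[(2E,6E)-farnesyl]-3-methoxycyclohex-2-en-1-one | COC1=CC(=O)[C@](Cl)(C/C=C(\C)CC/C=C(\C)CCC=C(C)C)[C@H](O[Si](C)(C)C(C)(C)C)[C@@H]1O[Si](C)(C)C(C)(C)C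
F3 | step 5 | Z-enaminone of 10 with 1-phenylethylamine (auxiliary stereochemistry not shown here or in F4) | CC(C)(C)[Si](C)(C)OC/C(OC)=C\C(=O)/C(C/C=C(\C)CC/C=C(\C)CCC=C(C)C)=C\NC(C)c1ccccc1
F4 | step 5 | (2S)-α-chloro aldimine of 11 with 1-phenylethylamine | CC(C)(C)[Si](C)(C)OC/C(OC)=C\C(=O)[C@@](Cl)(/C=N/C(C)c1ccccc1)C/C=C(\C)CC/C=C(\C)CCC=C(C)C
F5 | step 4 | (2E,7E,11E)-1-[(tert-butyldimethylsilyl)oxy]-5-(hydroxymethyl)-2-methoxy-8,12,16-trimethylheptadeca-2,7,11,15-tetraen-4-one (racemic) | CC(C)(C)[Si](C)(C)OC/C(OC)=C\C(=O)C(CO)C/C=C(\C)CC/C=C(\C)CCC=C(C)C
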